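## Analysis of the target

Locants used throughout: ring O1, C2 (lactone C=O), C3, C4, C5; exocyclic C6 (the CBr2 carbon); butyl chain C1'–C4'.

- Target 13 is a 5-ylidenefuran-2(5H)-one. It has one five-membered ring, O1–C2(=O)–C3=C4–C5, in which every carbon is sp2. C4 carries Br, C5 carries the exocyclic C5=C6Br2 unit, and C3 carries a butyl chain whose C1' bears the acetate.
- C1' is the only stereocenter. The SMILES encodes R (O > C3 > C2' > H).
- No second stereoelement can relay information to C1', so it must be set by reagent control. C5=C6 carries two identical bromines and has no E/Z issue.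
- The cross-conjugated array C2(=O)–C3=C4–C5=C6 is a strong acceptor, and the vinylic bromides at C4 and C6 can leave by addition–elimination. The enol ester O1–C5 is an acylating agent. The C1' acetate is allylic and prone to ionisation, SN2' attack and elimination.
- Three bromines must sit exactly at C4 (one) and C6 (two). Stepwise electrophilic bromination of a methyl or methylene precursor tends to stop at mixed bromination levels.
- C3=C4 is tetrasubstituted, and C1' must be set beside it and then survive all later steps.
- The feature that invites the chosen move is that C2 and C5, the two ring carbons flanking C3=C4, are both at the carboxyl oxidation level. C5=C6Br2 is simply the gem-dibromoolefin image of a C5=O group.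
- The ring O1–C2–C3=C4–C5 is therefore a maleic anhydride in disguise, which is in turn the doubly oxidised form of a 3,4-disubstituted furan ring. Only C4–Br versus C3–alkyl distinguishes C5 from C2.

## Retrosynthetic reasoning

**13 ⇒ 11.** The cut is the whole C5=C6 double bond, which removes C6 together with both of its bromines. Any cut inside the ring would leave an acyclic, tetrasubstituted bromoalkene whose geometry would have to be controlled. This cut leaves the ring intact, so the C3=C4 geometry never becomes a question. The precursor 11 has one bromine instead of three, no diene and no exocyclic alkene. The forward reaction is a Wittig-type gem-dibromoolefination through 12, and it must choose C5=O over C2=O. The C4 bromine and the branched C1' substituent are the only elements that can make that choice.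

**11 ⇒ 7 (through 8, 9 and 10).** The cuts are the two carbonyl oxygens at C2 and C5, so the anhydride ring becomes the aromatic furan ring of 7. Both α-carbons are raised to the same oxidation level, so the oxidation needs no regiocontrol. Whichever bridgehead C–H of 8 is broken first, 9 and 10 converge on 11. The gain is that the sensitive electrophilic ring is carried as a robust aromatic ring while the stereocenter is made.

**7 ⇒ 6 ⇒ 5.** The cuts are the O–acetyl bond and the C1'–H bond. C1' lies between a flat heteroaryl group and an n-propyl group, which is the substrate type that asymmetric transfer hydrogenation differentiates well. The forward steps must deliver hydride to one face of 5 and then acylate oxygen without touching the C1'–O bond.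

**5 ⇒ 1 + 2 (through 3 and 4).** The cut is C3–C1'. In 1 the two C–Br bonds are equivalent by symmetry, so the first bromine–lithium exchange has no regiochemical issue. The bromine that stays behind is the C4 bromine of 13, so C4 is never brominated. The acyl donor 2 brings C1'–C4' at the ketone level in one operation.

## Alternatives that were turned down

**Alternative 1:** This is the textbook route.
- *Disconnection:* O1–C5 and all three C–Br bonds, back to 2-butyl-4-oxopentanoic acid A1.
- *Forward key step:* exhaustive α-bromination of the keto acid, followed by cyclodehydration with dehydrogenation in hot concentrated mineral acid. This would give 3-butyl-4-bromo-5-(dibromomethylene)furan-2(5H)-one A2.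
- *Completion:* radical bromination at C1' to 4-bromo-3-(1-bromobutyl)-5-(dibromomethylene)furan-2(5H)-one A3, then displacement with acetate.
- *Reason turned down:* C1' is functionalised last, through a planar allyl-type radical and then a substitution at an allylic bromide. Nothing in A2 or A3 can bias a face, so the product is racemic and half the material is lost in a final resolution.
- The number of bromines at C6 is fixed by unselective enol bromination. The hot acid also excludes carrying the acetate earlier.

**Alternative 2:**
- *Disconnection:* O1–C5 and one C6–Br bond.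
- *Forward key step:* 5-exo-dig bromolactonisation of (R,E)-2-(1-acetoxybutyl)-3,5-dibromopent-2-en-4-ynoic acid A4, in which carboxyl and alkynyl are cis.
- *Merit:* the closure itself is sound, because the bromoalkyne is polarised so that oxygen attacks C5 and the bromonium ion ends on C6.
- *Reason turned down:* A4 is no simpler than 13. It holds the same tetrasubstituted C3=C4 bond, now acyclic, with Br and carboxyl trans.
- That arrangement requires a net anti addition of bromine and a carbon group across a diyne, whereas reliable carbometalations are syn.
- A C3 vinyl metal anti to the C4 bromine would eliminate back to the diyne. 6-endo closure also competes, and the step count rises.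

**Alternative 3:**
- *Disconnection:* C3–C1' together with C4–Br.
- *Forward key step:* a three-component bromo-aldol (β-halo Morita–Baylis–Hillman type) union. Bromide adds to methyl 5-(triisopropylsilyl)penta-2,4-diynoate A5, and the resulting allenolate is trapped by the C4 aldehyde under a chiral Lewis acid. The product would be methyl (E)-3-bromo-2-[(R)-1-hydroxybutyl]-5-(triisopropylsilyl)pent-2-en-4-ynoate A6.
- *Merit:* it is attractive because it sets the stereocenter and the bromoalkene at once.
- *Reason turned down:* three selectivities must all succeed in one step.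
  - Bromide must add 1,4 and not 1,6.
  - The aldehyde must approach the allenolate from the bromine side, yet Br and a slim alkynyl group are almost equal in size. Only the isomer with the ester cis to the alkyne can lactonise.
  - A linear, enolisable aldehyde must be differentiated facially.
- The risk therefore lies in three places, and three more steps are still needed after A6.

Key step: step 5

Remark: the descriptor read from the SMILES is R at C1'. The furan positions are named with the target locants (furan C-2 = C2, C-3 = C3, C-4 = C4, C-5 = C5).

## Route

Step 1
Reactants: 1 3,4-dibromofuran; 2 N-methoxy-N-methylbutanamide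
Product: 5 1-(4-bromofuran-3-yl)butan-1-one, via 4-bromo-3-furyllithium 3 (not isolated), via chelated tetrahedral adduct 4 (not isolated)
Conditions: n-BuLi (1.0 equiv), Et2O, –78 °C; then 2, –78 → –20 °C; 1 M HCl, 0 °C
Reagents that add atoms: none
Why: Bromine–lithium exchange on the symmetric dibromide is fast at –78 °C and stops after one exchange, and at this temperature 3 does not isomerise to the 2-lithio isomer. In the Weinreb ketone synthesis the chelated adduct 4 blocks a second addition until the acid quench.

Step 2
Reactants: 5 1-(4-bromofuran-3-yl)butan-1-one
Product: 6 (R)-1-(4-bromofuran-3-yl)butan-1-ol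
Conditions: RuCl[(R,R)-TsDPEN](p-cymene) (1 mol %), HCO2H–Et3N (5:2), 30 °C
Reagents that add atoms: none
Why: Noyori–Ikariya asymmetric transfer hydrogenation of a heteroaryl alkyl ketone. The CH/π contact between the η6-arene and the furan places the heteroaryl group beside the arene ligand, so the (R,R) catalyst should deliver hydride to the face that gives R at C1'. The aryl bromide and the furan are inert to the Ru hydride.

Step 3
Reactants: 6 (R)-1-(4-bromofuran-3-yl)butan-1-ol
Product: 7 (R)-1-(4-bromofuran-3-yl)butyl acetate
Conditions: Ac2O, pyridine, DMAP (5 mol %), CH2Cl2, 0 °C → rt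
Reagents that add atoms: acetic anhydride CC(=O)OC(C)=O
Why: DMAP-catalysed O-acylation forms only the O–acyl bond, so C1' keeps its configuration. The electron-poor bromofuran disfavours ionisation of the furylic acetate.

Step 4
Reactants: 7 (R)-1-(4-bromofuran-3-yl)butyl acetate
Product: 11 (R)-1-(4-bromo-2,5-dioxo-2,5-dihydrofuran-3-yl)butyl acetate, via furan endoperoxide 8 (not isolated), via C5-oxo pseudo-acid 9 (not isolated), via C2-oxo pseudo-acid 10 (not isolated)
Conditions: O2, tetraphenylporphyrin (cat.), hν (visible), i-Pr2NEt, CH2Cl2, –78 → 0 °C; cold 1 M KHSO4 wash, dry; then Dess–Martin periodinane, CH2Cl2, rt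
Reagents that add atoms: dioxygen O=O
Why: Singlet oxygen adds across C2/C5 of the furan in a [4+2] cycloaddition to give 8, and the amine triggers Kornblum–DeLaMare fragmentation at either bridgehead C–H to give 9 and 10. Dess–Martin oxidation of the lactol C–H funnels both regioisomers and all hemiacetal epimers into the single anhydride 11. C1', the acetate and the vinylic bromide take no part.

Step 5
Reactants: 11 (R)-1-(4-bromo-2,5-dioxo-2,5-dihydrofuran-3-yl)butyl acetate
Product: 13 (R)-1-[4-bromo-5-(dibromomethylene)-2-oxo-2,5-dihydrofuran-3-yl]butyl acetate, via spiro-oxaphosphetane 12 (not isolated)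
Conditions: CBr4 (1.5 equiv), PPh3 (3.0 equiv), CH2Cl2, 0 °C, 30 min (ylide preformed); then 11, –20 °C → rt
Reagents that add atoms: carbon tetrabromide BrC(Br)(Br)Br
Why: This is a Ramirez gem-dibromoolefination, i.e. a Wittig olefination of a cyclic anhydride carbonyl, the known reaction type that turns anhydrides into enol lactones. CBr4 and two PPh3 give Ph3P=CBr2 and Ph3PBr2 before 11 is added, so no free phosphine meets the bromoalkene; the ylide carbon then adds to C5=O, the adduct closes to the four-membered oxaphosphetane 12, and cycloreversion releases Ph3P=O and the C5=C6 bond. In one operation the step brings in C6, both C6–Br bonds and the exocyclic alkene, and converts the anhydride into the ylidene butenolide. No ring of the target is closed here, because the O1–C2–C3=C4–C5 ring is carried over from 11; if the first adduct opens to the keto carboxylate, it re-closes by 5-exo-trig attack of the carboxylate on the C5 ketone, which the cis C3=C4 geometry makes possible. The selectivity needed is C5=O over C2=O: the C4 bromine raises the electrophilicity of the adjacent C5=O by induction while its lone pair donates through C4=C3 into C2=O, and C2=O is screened by the branched C1' substituent whereas C5=O has only Br as a neighbour. The ylide carbon bears no hydrogen, so the proton shift to an unreactive stabilised acyl ylide, the usual dead end of anhydride olefinations, is not available. No stereocenter is formed, C5=C6 has no E/Z issue because both substituents on C6 are Br, and C1' is safe in the aprotic, non-basic medium. The acetate carbonyl is far less electrophilic than the anhydride and should stay untouched.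

## Compound list

1 | 3,4-dibromofuran | Brc1cocc1Br | starting material
2 | N-methoxy-N-methylbutanamide | CCCC(=O)N(C)OC | starting material
3 | (4-bromofuran-3-yl)lithium | [Li]c1cocc1Br | intermediate
4 | lithium 1-(4-bromofuran-3-yl)-1-[methoxy(methyl)amino]butan-1-olate | CCCC([O-])(N(C)OC)c1cocc1Br.[Li+] | intermediate
5 | 1-(4-bromofuran-3-yl)butan-1-one | CCCC(=O)c1cocc1Br | intermediate
6 | (R)-1-(4-bromofuran-3-yl)butan-1-ol | CCC[C@@H](O)c1cocc1Br | intermediate
7 | (R)-1-(4-bromofuran-3-yl)butyl acetate | CCC[C@@H](OC(C)=O)c1cocc1Br | intermediate
8 | (R)-1-(6-bromo-2,3,7-trioxabicyclo[2.2.1]hept-5-en-5-yl)butyl acetate (both bridgehead diastereomers) | CCC[C@@H](OC(C)=O)C1=C(Br)C2OOC1O2 | intermediate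
9 | (R)-1-(4-bromo-2-hydroxy-5-oxo-2,5-dihydrofuran-3-yl)butyl acetate (hemiacetal epimers) | CCC[C@@H](OC(C)=O)C1=C(Br)C(=O)OC1O | intermediate
10 | (R)-1-(4-bromo-5-hydroxy-2-oxo-2,5-dihydrofuran-3-yl)butyl acetate (hemiacetal epimers) | CCC[C@@H](OC(C)=O)C1=C(Br)C(O)OC1=O | intermediate
11 | (R)-1-(4-bromo-2,5-dioxo-2,5-dihydrofuran-3-yl)butyl acetate | CCC[C@@H](OC(C)=O)C1=C(Br)C(=O)OC1=O | intermediate
12 | spiro-oxaphosphetane from addition of the dibromo ylide to C5=O of 11 (C5 bonded to O–PPh3 and to CBr2–P, either configuration at C5) | CCC[C@@H](OC(C)=O)C1=C(Br)C2(OC1=O)OP(c3ccccc3)(c3ccccc3)(c3ccccc3)C2(Br)Br | intermediate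
13 | (R)-1-[4-bromo-5-(dibromomethylene)-2-oxo-2,5-dihydrofuran-3-yl]butyl acetate | CCC[C@@H](OC(C)=O)C1=C(Br)C(=C(Br)Br)OC1=O | target

## Step count and least certain steps

Total step count: 5. Longest linear sequence: 5 steps (1 → 5 → 6 → 7 → 11 → 13).

**Step 5 (key step).**
- The most likely failure is attack of phosphorus species on the substrate rather than on the carbonyl. This could be conjugate addition at C4 with loss of bromide, or halophilic debromination at the α,α-dibromo-β-keto phosphonium stage if the first adduct opens.
- The second risk is erosion of site selectivity by attack at C2=O, since both carbonyls are activated.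
- The fallback brings in C6 without phosphorus and adds the bromines afterwards, using known chemistry of this compound family. It sets out from 11 and returns at 13.
  1. MeMgBr (1 equiv, THF, –78 °C) adds to C5=O to give (R)-1-(4-bromo-5-hydroxy-5-methyl-2-oxo-2,5-dihydrofuran-3-yl)butyl acetate F1.
  2. P2O5 in CH2Cl2 dehydrates it to (R)-1-(4-bromo-5-methylene-2-oxo-2,5-dihydrofuran-3-yl)butyl acetate F2.
  3. Br2 adds to the exocyclic alkene to give (R)-1-[4,5-dibromo-5-(bromomethyl)-2-oxo-2,5-dihydrofuran-3-yl]butyl acetate F3.
  4. Et3N eliminates HBr to give (R)-1-[(5Z)-4-bromo-5-(bromomethylene)-2-oxo-2,5-dihydrofuran-3-yl]butyl acetate F4.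
  5. A second Br2 addition gives (R)-1-[4,5-dibromo-5-(dibromomethyl)-2-oxo-2,5-dihydrofuran-3-yl]butyl acetate F5, and a second elimination with Et3N gives 13.

**Step 4.**
- The bromine makes the furan electron-poor, so the cycloaddition may be slow. The endoperoxide may then decay by other pathways during long irradiation.
- The amine may deprotonate the γ-acidic C1'–H of the C5-oxo intermediates, which would erode the configuration.
- The fallback avoids both the peroxide and the amine. It sets out from 7 and returns at 11.
  1. NBS with NaHCO3 in aqueous acetone at –15 °C opens the furan to the cis-enedial (R)-1-[(E)-3-bromo-1,4-dioxobut-2-en-2-yl]butyl acetate F6, in which the two formyl groups are cis.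
  2. Pinnick oxidation (NaClO2, NaH2PO4, 2-methyl-2-butene) gives the maleic-type diacid (R,E)-2-(1-acetoxybutyl)-3-bromobut-2-enedioic acid F7, in which the carboxyl groups are cis.
  3. F7 closes to 11 on brief treatment with Ac2O.

**Step 2.**
- Facial discrimination may be incomplete. n-Propyl is larger than methyl, and the ortho bromine twists the furan out of the carbonyl plane and weakens the CH/π contact. Conversion may also be slow.
- The fallback replaces catalyst control with enzymatic resolution plus inversion, so that both enantiomers are used. It sets out from 5 and returns at 7, bypassing step 3.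
  1. NaBH4 in MeOH gives racemic 1-(4-bromofuran-3-yl)butan-1-ol F8.
  2. Burkholderia cepacia lipase with vinyl acetate in MTBE acetylates the R enantiomer (Kazlauskas rule) directly to 7 and leaves (S)-1-(4-bromofuran-3-yl)butan-1-ol F9.
  3. After separation, Mitsunobu reaction of F9 with acetic acid (PPh3, DIAD, THF, 0 °C) inverts C1' and also gives 7.

## Further compounds

F1 | step 5 | (R)-1-(4-bromo-5-hydroxy-5-methyl-2-oxo-2,5-dihydrofuran-3-yl)butyl acetate (C5 epimers) | CCC[C@@H](OC(C)=O)C1=C(Br)C(C)(O)OC1=O
F2 | step 5 | (R)-1-(4-bromo-5-methylene-2-oxo-2,5-dihydrofuran-3-yl)butyl acetate | CCC[C@@H](OC(C)=O)C1=C(Br)C(=C)OC1=O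
F3 | step 5 | (R)-1-[4,5-dibromo-5-(bromomethyl)-2-oxo-2,5-dihydrofuran-3-yl]butyl acetate (C5 epimers) | CCC[C@@H](OC(C)=O)C1=C(Br)C(Br)(CBr)OC1=O
F4 | step 5 | (R)-1-[(5Z)-4-bromo-5-(bromomethylene)-2-oxo-2,5-dihydrofuran-3-yl]butyl acetate | CCC[C@@H](OC(C)=O)C1=C(Br)/C(=C/Br)OC1=O
F5 | step 5 | (R)-1-[4,5-dibromo-5-(dibromomethyl)-2-oxo-2,5-dihydrofuran-3-yl]butyl acetate (C5 epimers) | CCC[C@@H](OC(C)=O)C1=C(Br)C(Br)(C(Br)Br)OC1=O
F6 | step 4 | (R)-1-[(E)-3-bromo-1,4-dioxobut-2-en-2-yl]butyl acetate (formyl groups cis) | CCC[C@@H](OC(C)=O)/C(C=O)=C(\Br)C=O
F7 | step 4 | (R,E)-2-(1-acetoxybutyl)-3-bromobut-2-enedioic acid (carboxyl groups cis) | CCC[C@@H](OC(C)=O)/C(C(O)=O)=C(\Br)C(O)=O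
F8 | step 2 | racemic 1-(4-bromofuran-3-yl)butan-1-ol | CCCC(O)c1cocc1Br
F9 | step 2 | (S)-1-(4-bromofuran-3-yl)butan-1-ol | CCC[C@H](O)c1cocc1Br
A1 | alternative 1 | 2-butyl-4-oxopentanoic acid | CCCCC(CC(C)=O)C(O)=O
A2 | alternative 1 | 3-butyl-4-bromo-5-(dibromomethylene)furan-2(5H)-one | CCCCC1=C(Br)C(=C(Br)Br)OC1=O
A3 | alternative 1 | racemic 4-bromo-3-(1-bromobutyl)-5-(dibromomethylene)furan-2(5H)-one | CCCC(Br)C1=C(Br)C(=C(Br)Br)OC1=O
A4 | alternative 2 | (R,E)-2-(1-acetoxybutyl)-3,5-dibromopent-2-en-4-ynoic acid | CCC[C@@H](OC(C)=O)/C(C(O)=O)=C(\Br)C#CBr
A5 | alternative 3 | methyl 5-(triisopropylsilyl)penta-2,4-diynoate | COC(=O)C#CC#C[Si](C(C)C)(C(C)C)C(C)C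
A6 | alternative 3 | methyl (E)-3-bromo-2-[(R)-1-hydroxybutyl]-5-(triisopropylsilyl)pent-2-en-4-ynoate | CCC[C@@H](O)/C(C(=O)OC)=C(\Br)C#C[Si](C(C)C)(C(C)C)C(C)C
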